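## The problem

- Target 18 is a 2,3-dihydrobenzofuran. Benzo ring A is fused to the oxygen heterocycle ring B; C2 of ring B carries the 3,4,5-trimethoxyphenyl ring C and C3 carries a hydroxymethyl group. C5 of ring A, para to the ring oxygen O1, carries an (E)-3-hydroxyprop-1-enyl chain.
- The only stereocentres are C2 (R) and C3 (S), adjacent and trans on a nearly flat five-membered ring. A substituent already fixed at C3 can direct a bond formed at C2 to the opposite face, so only C3 needs catalyst control.
- C2 is benzylic to an electron-rich arene and also bonded to an aryloxy oxygen, so acid can ionise the C2–O1 bond and scramble or open ring B.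
- The cinnamyl alcohol is equally acid-labile, and its styrene-type alkene accepts radicals, hydride and electrophiles. It should therefore be introduced late and unmasked without acid.
- Ring A has no oxygen at C7 and ring C has no free phenol, so the oxidative coupling of propenylphenols that usually builds this skeleton is not available. The C5 chain has to come from a cross-coupling at a halogenated ring A.
- The key step is made possible by the C2–C(aryl) bond, which ends on the carbon bearing O1. The C2 radical is stabilised by O1, is planar (so any C2 configuration in its precursor is irrelevant), and can be released from a 2,3-dihydrobenzofuran-2-carboxylic acid.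
- That acid is the ring-contracted form of a 3-bromo-3,4-dihydrocoumarin, whose C4 centre (the future C3) can be set by conjugate reduction of a flat coumarin.

## Retrosynthesis

**18 ⇒ 17 (two O–Si bonds).** Both primary alcohols are carried as tert-butyldimethylsilyl ethers and released together by fluoride. This avoids acid at the benzylic C2–O1 bond and at the allylic alcohol. The bulky silyl ether on the C3 arm also serves as the steric control element of the key step.

**17 ⇒ 15 + 16 (C5–alkenyl bond).** A Suzuki–Miyaura cut removes the whole three-carbon chain as boronate 16, which already has the E geometry and the protected alcohol. Placing this cut after the radical step keeps the styrene-type alkene out of a reaction that generates a nucleophilic carbon radical. A Heck or Wittig approach would need extra redox or protecting steps. The handle on ring A is chlorine rather than bromine. An electron-rich C–Cl bond should survive the nickel step beside an aryl iodide, and it still couples with palladium and a dialkylbiarylphosphine.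

**15 ⇒ 13 + 14 (C2–aryl bond, key step).** This cut removes ring C and the C2 stereocentre in one step. The precursor 13 has a single stereocentre, and its C2 configuration does not matter. The neighbouring cuts are less attractive: C2–C3 leads to a cis product, and O1–C2 demands a stereodefined benzylic alcohol. The forward reaction has to deliver the aryl group trans to the C3 arm and has to choose the C–I bond of 14 over the C–Cl bond of 13.

**13 ⇒ 11 + 12 (ester C–O bond).** The redox-active ester is made from acid 11 and N-hydroxyphthalimide 12 by carbodiimide coupling. Nothing else changes.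

**11 ⇒ 9, through 10 (O1–C2 bond).** Acid 11 is the product of a ring contraction. Hydroxide opens the lactone of bromide 9, and the phenoxide of 10 closes ring B by displacing bromide. The lactone oxygen becomes O1 and the benzylic stereocentre is carried over untouched. The alternative, hydrogenating a benzofuran-2-carboxylate, would have to create the C3 centre on a tetrasubstituted alkene. The forward reaction requires lactone opening to outrun loss of HBr.

**9 ⇒ 7, through 8 (C–Br bond).** The bromide comes from α-bromination of lactone 7 through silyl ketene acetal 8. The configuration at the brominated carbon is irrelevant, because it is erased in the key step.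

**7 ⇒ 6 (C4–H bond, the stereocentre).** Asymmetric copper hydride conjugate reduction of the flat coumarin 6 sets the only catalyst-controlled centre of the synthesis. The precursor is achiral and planar.

**6 ⇒ 5 ⇒ 3, through 4 (O–Si, then C–O for C–Cl).** Silyl ether 6 comes from alcohol 5. Alcohol 5 comes from chloride 3 by acetate displacement to 4 and acid-catalysed transesterification.

**3 ⇒ 1 + 2 (C4–C4a and lactone C–O bonds).** A Pechmann condensation of 4-chlorophenol 1 with ethyl 4-chloroacetoacetate 2 builds the coumarin. The para chlorine ends at the position that becomes C5 of the target.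

## Roads not taken

**Alternative 1: carbene C–H insertion closing C2–C3.**
- Cut and key step: the cut is the C2–C3 bond of ring B. Diazo ester A1 loses nitrogen on Rh2(S-PTTL)4, and the rhodium carbene inserts into the benzylic C–H bond of its own trimethoxybenzyl ether, giving the cis ester A2.
- Merits: ring B and both stereocentres arise in one catalytic step. The electron-rich benzylic C–H bond is well activated. A1 is only an O-alkylation and a diazo transfer away from simple building blocks.
- Weak points: insertion gives the 2,3-cis product, so C3 must be epimerised through its ester enolate. That enolate has O1 as a β-leaving group, and E1cB opening would erase both centres. Oxonium ylide formation at the ether oxygen followed by a [1,2]-shift competes with insertion. An aryldiazoacetate has to be handled, and ring C is fixed from the first step.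
- Comparison: this road is probably two or three steps shorter than the chosen plan and sets both centres with one catalyst. The chosen plan offers in return a directly trans product with no epimerisation next to a leaving group, no diazo compound, copper and nickel in place of rhodium, and a late aryl iodide that can be varied.

**Alternative 2: three-component conjunctive coupling.**
- Cut and key step: both aryl–carbon bonds, C2–ring C and C3–ring A, are cut. Aryllithium A3 adds to the boron of alkenylboronate 16. Pd(OAc)2 with a chiral ferrocenyl bisphosphine then couples the ate complex with aryl triflate A4, so ring C shifts from boron to the future C2 while ring A bonds to the future C3, giving the anti boronate A5.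
- Later steps: oxidation of the C–B bond of A5 and displacement of the fluoride, which the para ester activates, would close ring B.
- Merits: it is highly convergent. The metallate shift fixes the relative configuration and the ligand fixes the absolute one. Ring closure by fluoride displacement is reliable.
- Weak points: the β-substituent on 16 slows alkene binding to palladium, so direct Suzuki-type transfer from boron competes. Triflate A4 is ortho-substituted. The C5 ester of A5 still needs about four steps (reduce, oxidise, olefinate, reduce) to become the propenol chain.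
- Comparison: this road is better in convergence and in catalyst control of both centres. The chosen plan has a longer linear front end, but each of its steps has close precedent on its substrate class and its endgame is two steps.

**Alternative 3: asymmetric hydrogenation of a flat benzofuran.**
- Cut and key step: no skeletal bond is cut. Benzofuran diester A6 takes up H2 syn across C2=C3 on a chiral ruthenium N-heterocyclic carbene catalyst made from Ru(cod)(2-methylallyl)2, giving the cis diester A7.
- Merits: A6 is an easily assembled aromatic compound. The step is atom-economical and scalable, and both centres form at once.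
- Weak points: the C2=C3 bond of A6 is tetrasubstituted and push–pull, a harder case than 2-substituted benzofurans. The cis product needs the same risky C3 epimerisation as in alternative 1. The two esters of A7 must be told apart before the C5 chain can be built.
- Comparison: hydrogenation is the cleanest single operation of all four plans. The chosen plan has to set against this a key step that forms a skeletal bond, gives the trans isomer directly, and leaves only a coupling and a deprotection afterwards.

Key step: step 8

**Assumptions.**
- The target is taken as the (2R,3S)-trans isomer that its SMILES specifies.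
- (R)-DTBM-SEGPHOS is taken to deliver hydride to the face of coumarin 6 that gives (S)-7, by analogy with 4-arylcoumarins. If the sense proves opposite, the (S)-ligand is used and nothing else changes.

## Route

Step 1
Reactants: 1 4-chlorophenol; 2 ethyl 4-chloro-3-oxobutanoate (ethyl 4-chloroacetoacetate)
Product: 3 6-chloro-4-(chloromethyl)-2H-chromen-2-one
Conditions: conc. H2SO4, 0 °C → rt
Reagents that add atoms: none
Why: Pechmann condensation: acid-promoted transesterification, ring closure of the ketone onto the position ortho to the phenol oxygen and dehydration; the para chlorine leaves only the ortho positions open, and although the phenol is not activated this is the standard entry to 4-(chloromethyl)coumarins.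

Step 2
Reactants: 3 6-chloro-4-(chloromethyl)-2H-chromen-2-one
Product: 5 6-chloro-4-(hydroxymethyl)-2H-chromen-2-one, via acetate 4 (not isolated)
Conditions: KOAc, DMF, 60 °C; then conc. HCl, EtOH, reflux
Reagents that add atoms: potassium acetate, CC(=O)[O-].[K+]
Why: SN2 displacement of the activated primary chloride by acetate, then acid-catalysed transesterification of the acetate to ethanol; the coumarin lactone stays closed in acid.

Step 3
Reactants: 5 6-chloro-4-(hydroxymethyl)-2H-chromen-2-one
Product: 6 4-{[(tert-butyldimethylsilyl)oxy]methyl}-6-chloro-2H-chromen-2-one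
Conditions: TBSCl, imidazole, DMF, rt
Reagents that add atoms: tert-butyldimethylsilyl chloride, CC(C)(C)[Si](C)(C)Cl
Why: Standard silylation of a primary alcohol; the silyl ether tolerates the hydride, enolate, hydroxide, nickel and palladium steps that follow.

Step 4
Reactants: 6 4-{[(tert-butyldimethylsilyl)oxy]methyl}-6-chloro-2H-chromen-2-one
Product: 7 (4S)-4-{[(tert-butyldimethylsilyl)oxy]methyl}-6-chloro-3,4-dihydro-2H-chromen-2-one
Conditions: Cu(OAc)2·H2O (3 mol%), (R)-DTBM-SEGPHOS (3 mol%), (EtO)2MeSiH (1.2 equiv), t-BuOH, toluene, 0 °C; aq. NH4F work-up
Reagents that add atoms: none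
Why: Asymmetric copper hydride conjugate reduction of a 4-substituted coumarin: the ligated copper hydride adds hydride to C4 from one face of the flat lactone, t-BuOH protonates the copper enolate and the silane regenerates the hydride. The bulky bisphosphine sets C4 as S; this centre becomes C3 of the target, and the aryl chloride and silyl ether are inert.

Step 5
Reactants: 7 (4S)-4-{[(tert-butyldimethylsilyl)oxy]methyl}-6-chloro-3,4-dihydro-2H-chromen-2-one
Product: 9 (4S)-3-bromo-4-{[(tert-butyldimethylsilyl)oxy]methyl}-6-chloro-3,4-dihydro-2H-chromen-2-one (both C3 epimers), via trimethylsilyl ketene acetal 8 (not isolated)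
Conditions: LiN(SiMe3)2, Me3SiCl, THF, −78 °C; then NBS, −78 → −20 °C
Reagents that add atoms: N-bromosuccinimide, O=C1CCC(=O)N1Br; chlorotrimethylsilane, C[Si](C)(C)Cl (silyl group of 8 only)
Why: α-Bromination of a lactone through its silyl ketene acetal: deprotonation with in situ O-silylation traps the aryl ester enolate before it can fragment, and NBS then brominates 8 with no strong base present, so the product is not exposed to elimination. The C4 centre is not touched and the configuration at C3 does not matter.

Step 6
Reactants: 9 (4S)-3-bromo-4-{[(tert-butyldimethylsilyl)oxy]methyl}-6-chloro-3,4-dihydro-2H-chromen-2-one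
Product: 11 (3S)-3-{[(tert-butyldimethylsilyl)oxy]methyl}-5-chloro-2,3-dihydro-1-benzofuran-2-carboxylic acid (both C2 epimers), via ring-opened bromo phenol acid 10 (not isolated)
Conditions: KOH, THF/H2O, 0 °C → rt; then 1 M HCl to pH 4, 0 °C
Reagents that add atoms: potassium hydroxide, [K+].[OH-]
Why: Ring contraction of a 3-halo-3,4-dihydrocoumarin: hydroxide opens the activated aryl lactone and the phenoxide of 10 displaces the neighbouring bromide in a 5-exo-tet intramolecular Williamson etherification. The benzylic centre is a spectator and becomes C3 (S) of the dihydrobenzofuran.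

Step 7
Reactants: 11 (3S)-3-{[(tert-butyldimethylsilyl)oxy]methyl}-5-chloro-2,3-dihydro-1-benzofuran-2-carboxylic acid; 12 N-hydroxyphthalimide
Product: 13 1,3-dioxoisoindolin-2-yl (3S)-3-{[(tert-butyldimethylsilyl)oxy]methyl}-5-chloro-2,3-dihydro-1-benzofuran-2-carboxylate (both C2 epimers)
Conditions: DIC, DMAP (10 mol%), CH2Cl2, rt
Reagents that add atoms: none
Why: Carbodiimide esterification to the redox-active N-acyloxyphthalimide; epimerisation at C2 is of no consequence, and the ester is used after a short filtration.

Step 8
Reactants: 13 1,3-dioxoisoindolin-2-yl (3S)-3-{[(tert-butyldimethylsilyl)oxy]methyl}-5-chloro-2,3-dihydro-1-benzofuran-2-carboxylate; 14 5-iodo-1,2,3-trimethoxybenzene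
Product: 15 tert-butyl{[(2R,3S)-5-chloro-2-(3,4,5-trimethoxyphenyl)-2,3-dihydro-1-benzofuran-3-yl]methoxy}dimethylsilane
Conditions: NiCl2(glyme) (20 mol%), 4,4'-di-tert-butyl-2,2'-bipyridine (20 mol%), 14 (2 equiv), LiCl, DMF, undivided cell, Mg anode, reticulated vitreous carbon cathode carrying electrodeposited silver, constant current, rt
Reagents that add atoms: none
Why: Cathodic reduction gives bipyridine-ligated zerovalent nickel, which inserts into the C–I bond of 14 to give a divalent arylnickel iodide, while the electron-rich C–Cl bond of 13 is left alone. Single-electron reduction of the phthalimide ester of 13 cleaves the N–O bond and releases CO2 and phthalimide anion, leaving the planar C2 radical stabilised by O1. The arylnickel species captures this radical and the resulting trivalent alkyl(aryl)nickel forms the C2–aryl bond by reductive elimination; monovalent nickel is reduced again at the cathode while magnesium dissolves at the anode. The closest known reaction type is the nickel-electrocatalytic decarboxylative arylation of redox-active esters of α-alkoxy acids with aryl iodides. No ring is closed. The new C2 centre is under substrate control: the silyloxymethyl group on C3 shields its own face, so nickel and then the aryl group end up on the opposite face, and because the radical is planar both C2 epimers of 13 converge on the (2R,3S) trans product. The step needs trans over cis capture, C–I over C–Cl insertion and coupling over hydrodecarboxylation or β-hydride loss; the bulky silyl ether, the large reactivity gap between the two halides and the absence of any radical-accepting alkene secure these.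

Step 9
Reactants: 15 tert-butyl{[(2R,3S)-5-chloro-2-(3,4,5-trimethoxyphenyl)-2,3-dihydro-1-benzofuran-3-yl]methoxy}dimethylsilane; 16 (E)-tert-butyldimethyl{[3-(4,4,5,5-tetramethyl-1,3,2-dioxaborolan-2-yl)prop-2-en-1-yl]oxy}silane
Product: 17 tert-butyl{[(E)-3-[(2R,3S)-3-{[(tert-butyldimethylsilyl)oxy]methyl}-2-(3,4,5-trimethoxyphenyl)-2,3-dihydro-1-benzofuran-5-yl]prop-2-en-1-yl]oxy}dimethylsilane
Conditions: Pd(OAc)2 (5 mol%), SPhos (10 mol%), K3PO4, 1,4-dioxane/H2O, 80 °C
Reagents that add atoms: none
Why: Suzuki–Miyaura coupling of an aryl chloride with an alkenylboronate: the electron-rich dialkylbiarylphosphine lets zerovalent palladium insert into the electron-rich C–Cl bond, and transmetallation and reductive elimination keep the E geometry. Neither stereocentre is involved.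

Step 10
Reactants: 17 tert-butyl{[(E)-3-[(2R,3S)-3-{[(tert-butyldimethylsilyl)oxy]methyl}-2-(3,4,5-trimethoxyphenyl)-2,3-dihydro-1-benzofuran-5-yl]prop-2-en-1-yl]oxy}dimethylsilane
Product: 18 (E)-3-[(2R,3S)-3-(hydroxymethyl)-2-(3,4,5-trimethoxyphenyl)-2,3-dihydro-1-benzofuran-5-yl]prop-2-en-1-ol
Conditions: Bu4NF, THF, 0 °C → rt
Reagents that add atoms: none
Why: Fluoride cleavage of both primary silyl ethers under non-acidic conditions, which spares the benzylic C2–O1 bond and the allylic alcohol.

## Compound list

1 | 4-chlorophenol | Oc1ccc(Cl)cc1 | starting material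
2 | ethyl 4-chloro-3-oxobutanoate | CCOC(=O)CC(=O)CCl | starting material
3 | 6-chloro-4-(chloromethyl)-2H-chromen-2-one | O=C1C=C(CCl)c2cc(Cl)ccc2O1 | intermediate
4 | (6-chloro-2-oxo-2H-chromen-4-yl)methyl acetate | CC(=O)OCC1=CC(=O)Oc2ccc(Cl)cc12 | intermediate
5 | 6-chloro-4-(hydroxymethyl)-2H-chromen-2-one | O=C1C=C(CO)c2cc(Cl)ccc2O1 | intermediate
6 | 4-{[(tert-butyldimethylsilyl)oxy]methyl}-6-chloro-2H-chromen-2-one | CC(C)(C)[Si](C)(C)OCC1=CC(=O)Oc2ccc(Cl)cc12 | intermediate
7 | (4S)-4-{[(tert-butyldimethylsilyl)oxy]methyl}-6-chloro-3,4-dihydro-2H-chromen-2-one | O=C1C[C@H](CO[Si](C)(C)C(C)(C)C)c2cc(Cl)ccc2O1 | intermediate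
8 | (4S)-4-{[(tert-butyldimethylsilyl)oxy]methyl}-6-chloro-2-(trimethylsilyloxy)-4H-chromene | C[Si](C)(C)OC1=C[C@H](CO[Si](C)(C)C(C)(C)C)c2cc(Cl)ccc2O1 | intermediate
9 | (4S)-3-bromo-4-{[(tert-butyldimethylsilyl)oxy]methyl}-6-chloro-3,4-dihydro-2H-chromen-2-one, both C3 epimers | O=C1C(Br)[C@H](CO[Si](C)(C)C(C)(C)C)c2cc(Cl)ccc2O1 | intermediate
10 | (3S)-2-bromo-4-[(tert-butyldimethylsilyl)oxy]-3-(5-chloro-2-hydroxyphenyl)butanoic acid, both C2 epimers, present as its dipotassium salt | OC(=O)C(Br)[C@H](CO[Si](C)(C)C(C)(C)C)c1cc(Cl)ccc1O | intermediate
11 | (3S)-3-{[(tert-butyldimethylsilyl)oxy]methyl}-5-chloro-2,3-dihydro-1-benzofuran-2-carboxylic acid, both C2 epimers | OC(=O)C1Oc2ccc(Cl)cc2[C@H]1CO[Si](C)(C)C(C)(C)C | intermediate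
12 | N-hydroxyphthalimide | O=C1c2ccccc2C(=O)N1O | starting material
13 | 1,3-dioxoisoindolin-2-yl (3S)-3-{[(tert-butyldimethylsilyl)oxy]methyl}-5-chloro-2,3-dihydro-1-benzofuran-2-carboxylate, both C2 epimers | O=C(ON1C(=O)c2ccccc2C1=O)C1Oc2ccc(Cl)cc2[C@H]1CO[Si](C)(C)C(C)(C)C | intermediate
14 | 5-iodo-1,2,3-trimethoxybenzene | COc1cc(I)cc(OC)c1OC | starting material
15 | tert-butyl{[(2R,3S)-5-chloro-2-(3,4,5-trimethoxyphenyl)-2,3-dihydro-1-benzofuran-3-yl]methoxy}dimethylsilane | COc1cc([C@@H]2Oc3ccc(Cl)cc3[C@H]2CO[Si](C)(C)C(C)(C)C)cc(OC)c1OC | intermediate
16 | (E)-tert-butyldimethyl{[3-(4,4,5,5-tetramethyl-1,3,2-dioxaborolan-2-yl)prop-2-en-1-yl]oxy}silane | CC(C)(C)[Si](C)(C)OC/C=C/B1OC(C)(C)C(C)(C)O1 | starting material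
17 | tert-butyl{[(E)-3-[(2R,3S)-3-{[(tert-butyldimethylsilyl)oxy]methyl}-2-(3,4,5-trimethoxyphenyl)-2,3-dihydro-1-benzofuran-5-yl]prop-2-en-1-yl]oxy}dimethylsilane | COc1cc([C@@H]2Oc3ccc(/C=C/CO[Si](C)(C)C(C)(C)C)cc3[C@H]2CO[Si](C)(C)C(C)(C)C)cc(OC)c1OC | intermediate
18 | (E)-3-[(2R,3S)-3-(hydroxymethyl)-2-(3,4,5-trimethoxyphenyl)-2,3-dihydro-1-benzofuran-5-yl]prop-2-en-1-ol | COc1cc([C@@H]2Oc3ccc(/C=C/CO)cc3[C@H]2CO)cc(OC)c1OC | target

## Step count and least certain steps

Total: 10 steps. Longest linear sequence: 10 steps, from 1 to 18; compounds 12, 14 and 16 are purchased.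

**Step 8 (key step).**
- What may go wrong: poor facial selectivity in the capture of the C2 radical; hydrodecarboxylation when the radical or the ester is reduced further at the cathode; β-hydride loss from the alkylnickel intermediate, which is driven by aromatisation of ring B; and some insertion of nickel into the C–Cl bond.
- Fallback: the coupling would be run as a redox-neutral decarboxylative Negishi-type arylation with no electrode. Iodide 14 would be converted with i-PrMgCl·LiCl into (3,4,5-trimethoxyphenyl)magnesium chloride F1 and then with ZnCl2 into (3,4,5-trimethoxyphenyl)zinc chloride F2. Ester 13 would be coupled with F2 under NiCl2(glyme) and 4,4'-di-tert-butyl-2,2'-bipyridine in THF/DMF at rt. The route is rejoined at 15.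

**Step 4.**
- What may go wrong: over-reduction of the activated aryl lactone carbonyl after the conjugate reduction, and insufficient enantiofacial discrimination between the ring and the silyloxymethyl arm.
- Fallback: over-reduction would be made deliberate. Coumarin 6 would be treated with excess silane under the same copper catalyst to give (4S)-4-{[(tert-butyldimethylsilyl)oxy]methyl}-6-chloro-3,4-dihydro-2H-chromen-2-ol F3. This lactol would be oxidised back with PhI(OAc)2 and catalytic TEMPO in CH2Cl2. The route is rejoined at 7.

**Step 5.**
- What may go wrong: double bromination, fragmentation of the aryl ester enolate before silylation, and loss of HBr from the product back to the flat coumarin.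
- Fallback: the halide would be avoided altogether. Lactone 7 would be hydroxylated through its lithium enolate with 2-(phenylsulfonyl)-3-phenyloxaziridine to give (4S)-4-{[(tert-butyldimethylsilyl)oxy]methyl}-6-chloro-3-hydroxy-3,4-dihydro-2H-chromen-2-one F4. Methanolysis with K2CO3 in MeOH would give methyl (3S)-4-[(tert-butyldimethylsilyl)oxy]-3-(5-chloro-2-hydroxyphenyl)-2-hydroxybutanoate F5. An intramolecular Mitsunobu etherification (PPh3, DIAD) would close ring B to methyl (3S)-3-{[(tert-butyldimethylsilyl)oxy]methyl}-5-chloro-2,3-dihydro-1-benzofuran-2-carboxylate F6, and LiOH would hydrolyse the ester. The route is rejoined at 11, which also bypasses step 6.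

**Step 6.**
- What may go wrong: elimination of HBr by hydroxide acting as a base before the lactone opens, and partial loss of the silyl ether during the basic reaction or the acidification.
- Fallback: the ring contraction would be triggered by an alcohol and the acid released under neutral conditions. Bromide 9 would be treated with K2CO3 in allyl alcohol at 0 °C to give allyl (3S)-3-{[(tert-butyldimethylsilyl)oxy]methyl}-5-chloro-2,3-dihydro-1-benzofuran-2-carboxylate F7. The allyl group would then be transferred to morpholine with catalytic Pd(PPh3)4 in THF. The route is rejoined at 11.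

## Further compounds

F1 | step 8 | (3,4,5-trimethoxyphenyl)magnesium chloride | COc1cc([Mg]Cl)cc(OC)c1OC
F2 | step 8 | (3,4,5-trimethoxyphenyl)zinc chloride | COc1cc([Zn]Cl)cc(OC)c1OC
F3 | step 4 | (4S)-4-{[(tert-butyldimethylsilyl)oxy]methyl}-6-chloro-3,4-dihydro-2H-chromen-2-ol, both anomers | OC1C[C@H](CO[Si](C)(C)C(C)(C)C)c2cc(Cl)ccc2O1
F4 | step 5 | (4S)-4-{[(tert-butyldimethylsilyl)oxy]methyl}-6-chloro-3-hydroxy-3,4-dihydro-2H-chromen-2-one, both C3 epimers | O=C1C(O)[C@H](CO[Si](C)(C)C(C)(C)C)c2cc(Cl)ccc2O1
F5 | step 5 | methyl (3S)-4-[(tert-butyldimethylsilyl)oxy]-3-(5-chloro-2-hydroxyphenyl)-2-hydroxybutanoate, both C2 epimers | COC(=O)C(O)[C@H](CO[Si](C)(C)C(C)(C)C)c1cc(Cl)ccc1O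
F6 | step 5 | methyl (3S)-3-{[(tert-butyldimethylsilyl)oxy]methyl}-5-chloro-2,3-dihydro-1-benzofuran-2-carboxylate, both C2 epimers | COC(=O)C1Oc2ccc(Cl)cc2[C@H]1CO[Si](C)(C)C(C)(C)C
F7 | step 6 | allyl (3S)-3-{[(tert-butyldimethylsilyl)oxy]methyl}-5-chloro-2,3-dihydro-1-benzofuran-2-carboxylate, both C2 epimers | C=CCOC(=O)C1Oc2ccc(Cl)cc2[C@H]1CO[Si](C)(C)C(C)(C)C
A1 | alternative 1 | methyl 2-[5-bromo-2-(3,4,5-trimethoxybenzyloxy)phenyl]-2-diazoacetate | COC(=O)C(=[N+]=[N-])c1cc(Br)ccc1OCc1cc(OC)c(OC)c(OC)c1
A2 | alternative 1 | methyl (2R,3S)-5-bromo-2-(3,4,5-trimethoxyphenyl)-2,3-dihydro-1-benzofuran-3-carboxylate (cis) | COc1cc([C@@H]2Oc3ccc(Br)cc3[C@@H]2C(=O)OC)cc(OC)c1OC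
A3 | alternative 2 | (3,4,5-trimethoxyphenyl)lithium | [Li]c1cc(OC)c(OC)c(OC)c1
A4 | alternative 2 | methyl 4-fluoro-3-{[(trifluoromethyl)sulfonyl]oxy}benzoate | COC(=O)c1ccc(F)c(OS(=O)(=O)C(F)(F)F)c1
A5 | alternative 2 | methyl 3-[(1R,2S)-3-(tert-butyldimethylsilyloxy)-1-(4,4,5,5-tetramethyl-1,3,2-dioxaborolan-2-yl)-1-(3,4,5-trimethoxyphenyl)propan-2-yl]-4-fluorobenzoate (anti) | COc1cc([C@H](B2OC(C)(C)C(C)(C)O2)[C@H](CO[Si](C)(C)C(C)(C)C)c2cc(C(=O)OC)ccc2F)cc(OC)c1OC
A6 | alternative 3 | dimethyl 2-(3,4,5-trimethoxyphenyl)-1-benzofuran-3,5-dicarboxylate | COC(=O)c1ccc2oc(-c3cc(OC)c(OC)c(OC)c3)c(C(=O)OC)c2c1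
A7 | alternative 3 | dimethyl (2R,3S)-2-(3,4,5-trimethoxyphenyl)-2,3-dihydro-1-benzofuran-3,5-dicarboxylate (cis) | COc1cc([C@@H]2Oc3ccc(C(=O)OC)cc3[C@@H]2C(=O)OC)cc(OC)c1OC
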